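**Route in one sentence:** ring A is made last, by thermal electrocyclic ring expansion of a squarate-derived 2,3,4-trimethoxycyclobutenone whose sp3 carbon already carries the finished ring C/ring B unit as a 4-oxo-4H-pyran-2-yl group.

## Structural features

Grantioidinin (15) is an achiral flavone: benzo ring A (C4a, C5–C8, C8a) is fused to γ-pyranone ring C (O1, C2, C3, C4), and ring B, a 2,5-dimethoxyphenyl group, sits on C2. Ring A is hexasubstituted and carries oxygen on five contiguous carbons: the free hydroxyl at C5, methoxyls at C6, C7 and C8, and the ring oxygen O1 at C8a; only C4a carries carbon. Ring C bears a methoxyl at C3; there is no stereocentre, and the C2–C1' axis is not configurationally stable, so no stereochemical problem exists. Fragile points are the chelated peri 5-OH (it must stay free while six other oxygens are methyl ethers), the electron-rich rings A and B (oxidation, electrophilic halogenation), the γ-pyranone (nucleophilic ring opening, O-alkylation of the carbonyl) and the aryl methyl ethers (Lewis acids). The real difficulty is ring A: a penta-oxygenated benzene with one differentiated oxygen, which classical flavone routes buy with a multistep pentaoxygenated acetophenone and a final selective demethylation. The key step exploits two facts: C5–C6–C7–C8 is a chain of four oxygen-bearing carbons, which is the carbon skeleton of a dialkyl squarate, and C4a=C8a can be the C5=C6 double bond of a preformed γ-pyranone. Ring expansion of a squarate-derived cyclobutenone attached to that pyranone therefore builds ring A in one operation, the ketene oxygen becoming the free 5-OH and the carbinol oxygen the 8-OMe.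

## Logic of the disconnections

15 ⇒ 12 (key disconnection). The C4a–C5 bond of ring A is cut and C5 is reconnected to C8, which contracts ring A to the four-membered ring of 12 (reverse of a 4π opening followed by a 6π closure). The cut is made here because it removes the hexasubstituted benzene entirely: 12 is an isomer of 15 that already holds all six methyl ethers, and the only free hydroxyl of 15 arises from the ring ketone of 12. No protecting group and no late demethylation are needed. The forward step demands that the four-membered ring opens with the pyranyl group turned inward, and that the ketene closes on the pyranone CH carbon (future C4a) and not on O1.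

12 ⇒ 11. The O–CH3 bond at the quaternary carbon (future O8–CH3) is cut. At this stage the future O8 is a tertiary alcohol and the future O5 is a ketone, so telling them apart costs one simple alkylation instead of a selective reaction between two phenols. The forward step demands a near-neutral methylation that does not open the strained α-hydroxy ketone.

11 ⇒ 7 + 8. The bond between the carbinol carbon (future C8) and pyranone C6 (future C8a) is cut. This splits the molecule into a commercial, symmetric C4O4 block (8, which supplies C5–C8 and the 6- and 7-methoxyls) and a block holding rings B and C (7). The forward step demands metalation of 7 only at C6, next to the ring oxygen, and a single 1,2-addition to 8. Only this regiochemistry maps the carbinol carbon to C8 and the ketene carbonyl to C5.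

7 ⇒ 4 + 5. The C3–C4 bond of ring C and the O1–C6 bond are cut. Ring C then comes from an aryl ketone that already holds ring B and the C3 methoxyl (4) and a three-carbon acyl chloride (5). The forward step demands C-acylation (not O-acylation) of the enolate of 4 and ring closure through the aryl-ketone enol oxygen.

4 ⇒ 1 + 2. The aryl–carbonyl bond (future C1'–C2 bond) is cut, giving two commercial compounds. The forward step demands addition of 1 to 2 once only.

## Other disconnections considered

Alternative 1: the first plan that comes to mind cuts O1–C2 and C2–C3. Claisen–Schmidt condensation of the pentaoxygenated acetophenone A1 with the ring B aldehyde would give chalcone A2, Algar–Flynn–Oyamada oxidative cyclisation would give flavonol A3, and O3-methylation and selective O5-demethylation would finish. The chosen plan is preferred on three grounds. A1 is not simple: its penta-oxygenated ring has to be assembled from a trioxygenated phenol by acylation, nuclear oxidation and methylation, so the real difficulty is only moved into the starting material. A2 carries a 6'-methoxyl, a substitution type for which the oxidative cyclisation is expected to divert toward the five-membered aurone. The final demethylation must distinguish O5 from O3, both of which flank C4=O. The sequence would be roughly twice as long as the five steps proposed.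

Alternative 2: cut C4–C4a, C3–C4 and O1–C2. Carbonylative Sonogashira coupling and cyclisation of the o-iodophenol A4 with the ring B arylacetylene under zerovalent palladium catalysis would give flavone A5. A4 is a hexasubstituted penta-oxygenated benzene, no easier to make than A1, and oxidative addition into its di-ortho-substituted, electron-rich C–I bond should be slow. A5 lacks the C3 oxygen, which would need a separate C–H oxygenation and methylation, and O5 would still have to be demethylated. The plan shortens nothing at ring A.

Alternative 3: cut O1–C8a and C4–C4a with an aryne. The symmetric tetramethoxybenzyne A7, generated from dibromide A6, would be trapped by the enolate of β-ketoester A8 through O-arylation followed by attack of the aryl anion on the ester, giving the pentamethyl ether A9, which would then be demethylated at O5. The symmetry of A7 removes the regiochemical question, but β-ketoester enolates are expected to attack arynes through carbon (leading to acyl-alkylation) rather than through oxygen. A6 needs a tetraoxygenated arene and extra steps, and the O5/O3 demethylation problem remains. The risk is higher than in the chosen key step and the gain in simplicity smaller.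

Key step: step 5

Remark: the pyranone positions are numbered as in 7 throughout (C5–H next to the carbonyl, C6–H next to the ring oxygen). Compounds 3, 6, 10, 11, 12 and 14 each contain one stereocentre, are formed as racemates, and lose it before the target is reached, so their SMILES carry no configuration.

## Route

Step 1
Reactants: 1 2,5-dimethoxyphenylmagnesium bromide (commercial solution in THF); 2 N,2-dimethoxy-N-methylacetamide
Product: 4 1-(2,5-dimethoxyphenyl)-2-methoxyethan-1-one, via bromomagnesium hemiaminal chelate 3 (not isolated)
Conditions: THF, 0 °C to rt; then 1 M aq HCl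
Reagents that add atoms: none
Why: Weinreb ketone synthesis: the aryl Grignard reagent adds once because the magnesium chelate 3 persists until the acidic work-up, so no tertiary alcohol should form and the α-methoxyl is untouched.

Step 2
Reactants: 4 1-(2,5-dimethoxyphenyl)-2-methoxyethan-1-one; 5 (E)-3-ethoxyacryloyl chloride
Product: 7 2-(2,5-dimethoxyphenyl)-3-methoxy-4H-pyran-4-one, via enol ether diketone 6 (not isolated)
Conditions: MgBr2·OEt2, iPr2NEt, CH2Cl2, 0 °C to rt; aq HCl wash; then TFA, CH2Cl2, rt
Reagents that add atoms: none
Why: Soft enolisation gives the magnesium-chelated enolate of 4 (its only enolisable position), and Claisen-type C-acylation by 5 should give 6. Acid then promotes 6-endo-trig oxa-Michael addition of the aryl-ketone enol oxygen to the β-ethoxy enone and loss of ethanol, the usual cyclodehydration to a γ-pyranone.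

Step 3
Reactants: 7 2-(2,5-dimethoxyphenyl)-3-methoxy-4H-pyran-4-one; 8 3,4-dimethoxycyclobut-3-ene-1,2-dione (dimethyl squarate)
Product: 11 4-[6-(2,5-dimethoxyphenyl)-5-methoxy-4-oxo-4H-pyran-2-yl]-4-hydroxy-2,3-dimethoxycyclobut-2-en-1-one (racemic), via 6-lithiopyranone 9 (not isolated), via lithium alkoxide 10 (not isolated)
Conditions: lithium 2,2,6,6-tetramethylpiperidide (LiTMP, from 2,2,6,6-tetramethylpiperidine and n-BuLi), THF, −78 °C; cannulate into 8, THF, −78 °C; then aq NH4Cl, −78 °C to rt
Reagents that add atoms: none
Why: The hindered amide should deprotonate C6–H of 7 (an sp2 C–H next to the ring oxygen and β to the carbonyl, the counterpart of C2 lithiation of chromones), and 9 has no β-leaving group, so it should persist at −78 °C. 1,2-Addition of an sp2 organolithium to one carbonyl of a squarate diester is the standard entry to 4-substituted 4-hydroxycyclobutenones; inverse addition limits double addition, and the new carbinol centre is racemic and is erased in step 5.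

Step 4
Reactants: 11 4-[6-(2,5-dimethoxyphenyl)-5-methoxy-4-oxo-4H-pyran-2-yl]-4-hydroxy-2,3-dimethoxycyclobut-2-en-1-one
Product: 12 4-[6-(2,5-dimethoxyphenyl)-5-methoxy-4-oxo-4H-pyran-2-yl]-2,3,4-trimethoxycyclobut-2-en-1-one (racemic)
Conditions: MeI, Ag2O, 4 Å MS, MeCN, rt, dark
Reagents that add atoms: iodomethane, CI
Why: Purdie methylation (MeI/Ag2O) etherifies the tertiary carbinol under nearly neutral conditions, which should avoid base-induced ring opening of the strained α-hydroxy ketone. The enol ethers, aryl ethers and the pyranone carbonyl should be inert to MeI at room temperature.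

Step 5
Reactants: 12 4-[6-(2,5-dimethoxyphenyl)-5-methoxy-4-oxo-4H-pyran-2-yl]-2,3,4-trimethoxycyclobut-2-en-1-one
Product: 15 Grantioidinin, 2-(2,5-dimethoxyphenyl)-5-hydroxy-3,6,7,8-tetramethoxy-4H-chromen-4-one, via dienylketene 13 (not isolated), via cyclohexadienone 14 (not isolated)
Conditions: degassed p-xylene (0.02 M), 138 °C, Ar
Reagents that add atoms: none
Why: Heating 12 should cause conrotatory 4π electrocyclic opening of the C1–C4 bond of the cyclobutenone to dienylketene 13; the donor methoxyl on the sp3 carbon rotates outward (torquoselectivity of donor substituents), which turns the pyranyl group inward, cis to the ketene. The electrophilic ketene carbon is then attacked by pyranone C5, the nucleophilic α-carbon of the vinylogous ester, in a 6π electrocyclisation that forms the C4a–C5 bond and closes ring A as the six-membered carbocycle of cyclohexadienone 14. Enolisation of 14 (loss of the C4a hydrogen) should give phenol 15, driven by aromatisation and by the O5–H···O=C4 hydrogen bond. The closest known reaction type is the Moore ring expansion of squarate-derived 4-aryl-, 4-heteroaryl- and 4-alkenyl-4-alkoxycyclobutenones to oxygenated phenols and hydroquinones. No stereocentre is created and the one in 12 is destroyed. Three selectivities are needed: inward rotation of the pyranyl group, secured by the 4-methoxyl; closure at C5 and not at ring oxygen O1, secured because O-attack would give an oxonium ylide that can only revert, whereas C-attack leads irreversibly to the arene; and OH at C5 with OMe at C8, fixed by connectivity, since the ketene carbonyl carbon bonds to C4a next to C4=O and the methoxylated sp3 carbon is already bonded to the future C8a.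

## Compound list

1 | 2,5-dimethoxyphenylmagnesium bromide | COc1ccc(OC)c([Mg]Br)c1 | starting material
2 | N,2-dimethoxy-N-methylacetamide | COCC(=O)N(C)OC | starting material
3 | bromomagnesium 1-(2,5-dimethoxyphenyl)-2-methoxy-1-[methoxy(methyl)amino]ethan-1-olate (racemic chelate) | COCC(O[Mg]Br)(N(C)OC)c1cc(OC)ccc1OC | intermediate
4 | 1-(2,5-dimethoxyphenyl)-2-methoxyethan-1-one | COCC(=O)c1cc(OC)ccc1OC | intermediate
5 | (E)-3-ethoxyacryloyl chloride | CCO/C=C/C(=O)Cl | starting material
6 | (E)-1-(2,5-dimethoxyphenyl)-5-ethoxy-2-methoxypent-4-ene-1,3-dione (racemic, enolisable) | CCO/C=C/C(=O)C(OC)C(=O)c1cc(OC)ccc1OC | intermediate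
7 | 2-(2,5-dimethoxyphenyl)-3-methoxy-4H-pyran-4-one | COc1ccc(OC)c(-c2occc(=O)c2OC)c1 | intermediate
8 | 3,4-dimethoxycyclobut-3-ene-1,2-dione (dimethyl squarate) | COC1=C(OC)C(=O)C1=O | starting material
9 | [6-(2,5-dimethoxyphenyl)-5-methoxy-4-oxo-4H-pyran-2-yl]lithium | COc1ccc(OC)c(-c2oc([Li])cc(=O)c2OC)c1 | intermediate
10 | lithium 1-[6-(2,5-dimethoxyphenyl)-5-methoxy-4-oxo-4H-pyran-2-yl]-2,3-dimethoxy-4-oxocyclobut-2-en-1-olate (racemic) | COC1=C(OC)C(O[Li])(c2cc(=O)c(OC)c(-c3cc(OC)ccc3OC)o2)C1=O | intermediate
11 | 4-[6-(2,5-dimethoxyphenyl)-5-methoxy-4-oxo-4H-pyran-2-yl]-4-hydroxy-2,3-dimethoxycyclobut-2-en-1-one (racemic) | COC1=C(OC)C(O)(c2cc(=O)c(OC)c(-c3cc(OC)ccc3OC)o2)C1=O | intermediate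
12 | 4-[6-(2,5-dimethoxyphenyl)-5-methoxy-4-oxo-4H-pyran-2-yl]-2,3,4-trimethoxycyclobut-2-en-1-one (racemic) | COC1=C(OC)C(OC)(c2cc(=O)c(OC)c(-c3cc(OC)ccc3OC)o2)C1=O | intermediate
13 | (3Z)-4-[6-(2,5-dimethoxyphenyl)-5-methoxy-4-oxo-4H-pyran-2-yl]-2,3,4-trimethoxybuta-1,3-dien-1-one | O=C=C(OC)/C(OC)=C(OC)\c1cc(=O)c(OC)c(-c2cc(OC)ccc2OC)o1 | intermediate
14 | 2-(2,5-dimethoxyphenyl)-3,6,7,8-tetramethoxy-4H-chromene-4,5(4aH)-dione (racemic) | O=C1C(OC)=C(OC)C(OC)=C2OC(-c3cc(OC)ccc3OC)=C(OC)C(=O)C12 | intermediate
15 | Grantioidinin, 2-(2,5-dimethoxyphenyl)-5-hydroxy-3,6,7,8-tetramethoxy-4H-chromen-4-one | COc1ccc(OC)c(-c2oc3c(OC)c(OC)c(OC)c(O)c3c(=O)c2OC)c1 | target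

## Step count and least certain steps

Total step count: 5. Longest linear sequence: 5 steps (1 and 2 → 4 → 7 → 11 → 12 → 15); 5 and 8 enter at steps 2 and 3.

**Step 5 (key step).** The most likely failure is slow 6π closure onto the pyranone C5=C6 bond, which is less electron-rich than a simple alkenyl or aryl partner. The dienylketene would then be consumed by dimerisation or by capture with adventitious nucleophiles before ring A forms. The fallback gives up the ring expansion and builds ring C onto a preformed ring A by classical chemistry; it sets out from 4 and comes back to the route at 15. Ethoxycarbonylation of 4 (NaH, diethyl carbonate, THF, reflux) would give ethyl 3-(2,5-dimethoxyphenyl)-2-methoxy-3-oxopropanoate F1. Mentzer thermal condensation of F1 with commercial 3,4,5-trimethoxyphenol (Ph2O, 250 °C) would give 2-(2,5-dimethoxyphenyl)-3,5,6,7-tetramethoxy-4H-chromen-4-one F2. Chelation-directed cleavage of the peri methyl ether (BCl3, CH2Cl2, −78 to 0 °C) would give 2-(2,5-dimethoxyphenyl)-5-hydroxy-3,6,7-trimethoxy-4H-chromen-4-one F3. Elbs persulfate oxidation (K2S2O8, aq KOH, pyridine, rt), which attacks para to the phenoxide oxygen, would give potassium 2-(2,5-dimethoxyphenyl)-5-hydroxy-3,6,7-trimethoxy-4-oxo-4H-chromen-8-yl sulfate F4. Hydrolysis (aq HCl, 80 °C) would give 2-(2,5-dimethoxyphenyl)-5,8-dihydroxy-3,6,7-trimethoxy-4H-chromen-4-one F5. Methylation of the non-chelated 8-OH (Me2SO4, one equivalent, K2CO3, acetone, Ar) would then give 15.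

**Step 3.** Possible failures are metalation at a competing site (C5–H or ring B ortho to a methoxyl), decay of the lithiated pyranone by self-condensation or by amide addition and ring opening, and double addition to 8. The fallback separates metalation from addition and uses a milder, isolable handle; it sets out from 7 and comes back at 11. Zincation of 7 with TMPZnCl·LiCl (THF, rt) would give [6-(2,5-dimethoxyphenyl)-5-methoxy-4-oxo-4H-pyran-2-yl]zinc chloride F6. Iodinolysis (I2, THF) would give 2-(2,5-dimethoxyphenyl)-6-iodo-3-methoxy-4H-pyran-4-one F7, which is isolated and also proves the site of metalation. Iodine–magnesium exchange (iPrMgCl·LiCl, THF, −40 °C) would give [6-(2,5-dimethoxyphenyl)-5-methoxy-4-oxo-4H-pyran-2-yl]magnesium chloride F8, which is added to 8 at −40 °C and gives 11 after aq NH4Cl.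

**Step 2.** Possible failures are O-acylation of the enolate, conjugate addition to or oligomerisation of the β-alkoxyacryloyl chloride, and premature hydrolysis of the enol ether. The fallback assembles the same three carbons as a two-carbon and then a one-carbon unit; it sets out from 4 and comes back at 7. C-acetylation of 4 (AcCl, MgBr2·OEt2, iPr2NEt, CH2Cl2) would give 1-(2,5-dimethoxyphenyl)-2-methoxybutane-1,3-dione F9. Condensation at the terminal methyl with DMF dimethyl acetal (toluene, 90 °C) would give (E)-1-(2,5-dimethoxyphenyl)-5-(dimethylamino)-2-methoxypent-4-ene-1,3-dione F10. Acid (TFA, CH2Cl2, rt) would close it to 7.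

**Step 4.** Possible failures are sluggish etherification of the hindered tertiary carbinol, silver- or base-promoted ring opening or rearrangement of the α-hydroxy cyclobutenone, and O-alkylation of the pyranone carbonyl during a long reaction. The fallback never isolates the free carbinol: it sets out from 10, the lithium alkoxide formed in step 3, which is trapped in the same flask with MeOTf (THF, −78 to 0 °C) and comes back at 12. The alkoxide is far more nucleophilic than the pyranone carbonyl, and no new compound is involved.

## Further compounds

F1 | step 5 | ethyl 3-(2,5-dimethoxyphenyl)-2-methoxy-3-oxopropanoate (racemic) | CCOC(=O)C(OC)C(=O)c1cc(OC)ccc1OC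
F2 | step 5 | 2-(2,5-dimethoxyphenyl)-3,5,6,7-tetramethoxy-4H-chromen-4-one | COc1ccc(OC)c(-c2oc3cc(OC)c(OC)c(OC)c3c(=O)c2OC)c1
F3 | step 5 | 2-(2,5-dimethoxyphenyl)-5-hydroxy-3,6,7-trimethoxy-4H-chromen-4-one | COc1ccc(OC)c(-c2oc3cc(OC)c(OC)c(O)c3c(=O)c2OC)c1
F4 | step 5 | potassium 2-(2,5-dimethoxyphenyl)-5-hydroxy-3,6,7-trimethoxy-4-oxo-4H-chromen-8-yl sulfate | COc1ccc(OC)c(-c2oc3c(OS(=O)(=O)[O-])c(OC)c(OC)c(O)c3c(=O)c2OC)c1.[K+]
F5 | step 5 | 2-(2,5-dimethoxyphenyl)-5,8-dihydroxy-3,6,7-trimethoxy-4H-chromen-4-one | COc1ccc(OC)c(-c2oc3c(O)c(OC)c(OC)c(O)c3c(=O)c2OC)c1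
F6 | step 3 | [6-(2,5-dimethoxyphenyl)-5-methoxy-4-oxo-4H-pyran-2-yl]zinc chloride | COc1ccc(OC)c(-c2oc([Zn]Cl)cc(=O)c2OC)c1
F7 | step 3 | 2-(2,5-dimethoxyphenyl)-6-iodo-3-methoxy-4H-pyran-4-one | COc1ccc(OC)c(-c2oc(I)cc(=O)c2OC)c1
F8 | step 3 | [6-(2,5-dimethoxyphenyl)-5-methoxy-4-oxo-4H-pyran-2-yl]magnesium chloride | COc1ccc(OC)c(-c2oc([Mg]Cl)cc(=O)c2OC)c1
F9 | step 2 | 1-(2,5-dimethoxyphenyl)-2-methoxybutane-1,3-dione (racemic) | CC(=O)C(OC)C(=O)c1cc(OC)ccc1OC
F10 | step 2 | (E)-1-(2,5-dimethoxyphenyl)-5-(dimethylamino)-2-methoxypent-4-ene-1,3-dione (racemic) | CN(C)/C=C/C(=O)C(OC)C(=O)c1cc(OC)ccc1OC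
F0 | step 4 | none | none
A1 | alternative 1 | 1-(2-hydroxy-3,4,5,6-tetramethoxyphenyl)ethan-1-one | CC(=O)c1c(O)c(OC)c(OC)c(OC)c1OC
A2 | alternative 1 | (E)-3-(2,5-dimethoxyphenyl)-1-(2-hydroxy-3,4,5,6-tetramethoxyphenyl)prop-2-en-1-one | COc1ccc(OC)c(/C=C/C(=O)c2c(O)c(OC)c(OC)c(OC)c2OC)c1
A3 | alternative 1 | 2-(2,5-dimethoxyphenyl)-3-hydroxy-5,6,7,8-tetramethoxy-4H-chromen-4-one | COc1ccc(OC)c(-c2oc3c(OC)c(OC)c(OC)c(OC)c3c(=O)c2O)c1
A4 | alternative 2 | 2-iodo-3,4,5,6-tetramethoxyphenol | COc1c(O)c(I)c(OC)c(OC)c1OC
A5 | alternative 2 | 2-(2,5-dimethoxyphenyl)-5,6,7,8-tetramethoxy-4H-chromen-4-one | COc1ccc(OC)c(-c2cc(=O)c3c(OC)c(OC)c(OC)c(OC)c3o2)c1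
A6 | alternative 3 | 1,2-dibromo-3,4,5,6-tetramethoxybenzene | COc1c(Br)c(Br)c(OC)c(OC)c1OC
A7 | alternative 3 | 3,4,5,6-tetramethoxybenzyne (1,2-didehydro-3,4,5,6-tetramethoxybenzene) | COC1=C(OC)C(OC)=C(OC)C#C1
A8 | alternative 3 | methyl 3-(2,5-dimethoxyphenyl)-2-methoxy-3-oxopropanoate (racemic) | COC(=O)C(OC)C(=O)c1cc(OC)ccc1OC
A9 | alternative 3 | 2-(2,5-dimethoxyphenyl)-3,5,6,7,8-pentamethoxy-4H-chromen-4-one | COc1ccc(OC)c(-c2oc3c(OC)c(OC)c(OC)c(OC)c3c(=O)c2OC)c1
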